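The target is the hetero-Diels–Alder adduct of (+)-β-pinene and an isobutylidene trione, so everything rests on a convergent build of ring A, the tetramethylcyclohexanetrione carbocycle. The key step is an Effenberger-type [3+3] annulation: the silyl enol ether of 3-methylbutan-2-one (tetrasubstituted C=C) is C-acylated twice by dimethylmalonyl dichloride in one flask, forming the CMe2–C(=O) bond to the central ketone and the CH2–C(=O) bond to the later enol-ether carbon and so closing ring A from two open-chain pieces. It exploits the 1,3,5-tricarbonyl pattern of ring A, whose CH2 and CMe2 carbons are the α and α′ positions of one ketone. Knoevenagel condensation and cycloaddition then add ring B, the spiro-dihydropyran, and both new stereocenters.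

Key step: step 2

Assumption (remark on the chemistry): the target carries the pinane skeleton of (1R,5R)-(+)-β-pinene, not that of the more common (−)-enantiomer; (+)-β-pinene of high enantiomeric purity is taken as a purchasable starting material.

Step 1
Reactants: 1 3-methylbut-3-en-2-one
Product: 2 triethyl[(3-methylbut-2-en-2-yl)oxy]silane (triethylsilyl enol ether of 3-methylbutan-2-one with the tetrasubstituted C=C)
Conditions: Et3SiH (1.1 equiv), RhCl(PPh3)3 (0.5 mol %), THF, 50 °C; distillation
Reagents that add atoms: triethylsilane, CC[SiH](CC)CC
Why: Rhodium-catalysed 1,4-hydrosilylation of an enone puts hydrogen on the terminal CH2 and silicon on oxygen, so the enol double bond can only lie between the carbonyl carbon and the CMe2 carbon (regiospecific, no stereocenter, no E/Z isomers).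

Step 2
Reactants: 2 triethyl[(3-methylbut-2-en-2-yl)oxy]silane; 3 2,2-dimethylpropanedioyl dichloride (dimethylmalonyl dichloride)
Product: 5 2,2,4,4-tetramethylcyclohexane-1,3,5-trione (syncarpic acid), via 2,2,4,4-tetramethyl-3,5-dioxohexanoyl chloride 4 (not isolated)
Conditions: 2 added slowly to 3 (1.1 equiv) and TiCl4 (2.2 equiv), CH2Cl2, −78 → −20 °C; then Bu3N (2.5 equiv), −20 °C → rt; 1 M HCl, acid/base extraction
Reagents that add atoms: none
Why: TiCl4-activated 3 acylates the nucleophilic CMe2 carbon of silyl enol ether 2 (Mukaiyama-type C-acylation with loss of Et3SiCl), which forms the bond between that quaternary carbon and the future central ring ketone and gives the chelated acid chloride 4; Bu3N then turns the terminal methyl ketone of 4, its only enolizable site, into a titanium enolate whose CH2 carbon attacks the remaining acid chloride (titanium Claisen/Dieckmann-type acylation), forming the CH2–C(=O) bond. The closest known reaction types are the Effenberger cyclization of ketone enol ethers with malonyl dichloride to cyclohexane-1,3,5-triones and TiCl4/amine Claisen condensations of ketones with acid chlorides. Ring A, the only ring closed, forms by a 6-(enolendo)-exo-trig C-acylation. No stereocenter is created, since 5 is achiral and mirror-symmetric. The step needs acylation of only one acid chloride of 3 in the first stage, which inverse addition of 2 to a slight excess of 3 at −78 °C and the absence of any α-hydrogen in 3 should secure, and closure through carbon and not through the enol oxygen in the second stage, which the oxophilic titanium enolate and the chelation of 5 as a titanium β-diketonate should favour. An enol lactone formed by closure through oxygen would remain an acyl donor under these conditions and should be funnelled to the same chelate.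

Step 3
Reactants: 5 2,2,4,4-tetramethylcyclohexane-1,3,5-trione; 6 2-methylpropanal (1.5 equiv)
Product: 8 2,2,4,4-tetramethyl-6-(2-methylpropylidene)cyclohexane-1,3,5-trione, via piperidine Mannich base 7 (not isolated)
Conditions: piperidine (1.1 equiv), CH2Cl2, 0 °C → rt; then 1 M HCl (aq), Et2O, rt; used without chromatography
Reagents that add atoms: none
Why: Knoevenagel condensation routed through the Mannich adduct: the enol of 5 attacks the iminium ion from 6 and piperidine, adduct 7 ties up all of 5 so that no second trione can add, and acid then expels piperidine to give the conjugated trione 8, which has no stereocenter and no geometrical isomers.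

Step 4
Reactants: 8 2,2,4,4-tetramethyl-6-(2-methylpropylidene)cyclohexane-1,3,5-trione; 9 (1R,5R)-6,6-dimethyl-2-methylidenebicyclo[3.1.1]heptane ((+)-β-pinene)
Product: 10 (1S,2S,4'R,5R)-6,6,6',6',8',8'-hexamethyl-4'-(propan-2-yl)-3',4'-dihydrospiro[bicyclo[3.1.1]heptane-2,2'-chromene]-5',7'(6'H,8'H)-dione (the target)
Conditions: 9 (2 equiv), toluene, 80 °C, sealed tube; chromatography on silica gel to remove the C4' epimer
Reagents that add atoms: none
Why: Hetero-Diels–Alder reaction with inverse electron demand between the 1-oxadiene O=C–C=CH(iPr) of 8 (either of its two equivalent ring carbonyls, isopropyl outside) and the 1,1-disubstituted alkene of 9 should close ring B with oxygen on the more substituted alkene carbon; attack on the alkene face anti to the gem-dimethyl bridge sets the spiro centre (S), while the CH(iPr) centre (R) arises from the transition state that holds the bridgehead CH of the pinane under the heterodiene, so that the C4' epimer is expected alongside and is removed by chromatography.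

Compound list
1 | 3-methylbut-3-en-2-one | CC(=C)C(C)=O | starting material
2 | triethyl[(3-methylbut-2-en-2-yl)oxy]silane | CC(C)=C(C)O[Si](CC)(CC)CC | intermediate
3 | 2,2-dimethylpropanedioyl dichloride (dimethylmalonyl dichloride) | CC(C)(C(Cl)=O)C(Cl)=O | starting material
4 | 2,2,4,4-tetramethyl-3,5-dioxohexanoyl chloride (formed in the flask, not isolated) | CC(=O)C(C)(C)C(=O)C(C)(C)C(Cl)=O | intermediate
5 | 2,2,4,4-tetramethylcyclohexane-1,3,5-trione (syncarpic acid, drawn as the triketo tautomer) | CC1(C)C(=O)CC(=O)C(C)(C)C1=O | intermediate
6 | 2-methylpropanal (isobutyraldehyde) | CC(C)C=O | starting material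
7 | 3-hydroxy-4,4,6,6-tetramethyl-2-[2-methyl-1-(piperidin-1-yl)propyl]cyclohex-2-ene-1,5-dione (piperidine Mannich base, racemic, formed in the flask, not isolated) | CC(C)C(N1CCCCC1)C1=C(O)C(C)(C)C(=O)C(C)(C)C1=O | intermediate
8 | 2,2,4,4-tetramethyl-6-(2-methylpropylidene)cyclohexane-1,3,5-trione | CC(C)C=C1C(=O)C(C)(C)C(=O)C(C)(C)C1=O | intermediate
9 | (1R,5R)-6,6-dimethyl-2-methylidenebicyclo[3.1.1]heptane ((+)-β-pinene) | C=C1CC[C@@H]2C[C@H]1C2(C)C | starting material
10 | (1S,2S,4'R,5R)-6,6,6',6',8',8'-hexamethyl-4'-(propan-2-yl)-3',4'-dihydrospiro[bicyclo[3.1.1]heptane-2,2'-chromene]-5',7'(6'H,8'H)-dione (ring oxygen anti to the gem-dimethyl bridge, isopropyl cis to the pinane bridgehead CH across ring B) | CC(C)[C@H]1C[C@]2(CC[C@@H]3C[C@H]2C3(C)C)OC2=C1C(=O)C(C)(C)C(=O)C2(C)C | target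

Total step count: 4
Longest linear sequence: 4 steps (1 → 2 → 5 → 8 → 10); 3, 6 and 9 enter as purchased materials.

Steps most likely to fail

1. Step 2. The second acylation may close through the enol oxygen of the methyl ketone instead of through its carbon, or enolization by TiCl4/Bu3N may be too slow, so that the acid chloride is lost to hydrolysis at work-up. Fallback, setting out from 2 (with 3) and coming back at 5: the cascade is interrupted after the first acylation (TiCl4, CH2Cl2, −78 °C) by a quench with methanol and pyridine, which turns the remaining acid chloride into the ester and should give the isolable methyl 2,2,4,4-tetramethyl-3,5-dioxohexanoate F1. Dieckmann condensation of F1 with lithium diisopropylamide (2.2 equiv, THF, −78 °C → rt; 1 M HCl) then closes ring A through the methyl ketone enolate and the ester with loss of methanol and returns to 5.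

2. Step 4. Poor discrimination between the two orientations of the heterodiene over the pinane (bridgehead CH or ring CH2 under the diene) may leave the target as the minor C4' epimer, and hydrogen transfer from the allylic CH2 of 9 (ene reaction) may compete with cycloaddition. Fallback, setting out from 8 (with 9) and coming back at 8: the separated unwanted epimer, (1S,2S,4'S,5R)-6,6,6',6',8',8'-hexamethyl-4'-(propan-2-yl)-3',4'-dihydrospiro[bicyclo[3.1.1]heptane-2,2'-chromene]-5',7'(6'H,8'H)-dione F2, is not discarded but heated (1,2-dichlorobenzene, 180 °C, sealed tube). This should bring about retro-hetero-Diels–Alder cleavage into 8 and 9, which are resubjected to step 4, so that the wrong isomer is recycled instead of relying on kinetic selectivity alone.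

3. Step 3. The free alkylidene trione may be lost during liberation and isolation through conjugate addition of water or of a second molecule of 5, or through oligomerization. Fallback, setting out from 5 and coming back at 10: the Mannich base 7 is collected as a solid instead of being treated with HCl and is heated with 9 (2 equiv) and AcOH (1.1 equiv) in toluene at 80 °C, so that the heterodiene is released slowly and trapped by cycloaddition as it forms. This fallback makes no new compound (F0).

Further compounds
F1 | step 2 | methyl 2,2,4,4-tetramethyl-3,5-dioxohexanoate | COC(=O)C(C)(C)C(=O)C(C)(C)C(C)=O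
F2 | step 4 | (1S,2S,4'S,5R)-6,6,6',6',8',8'-hexamethyl-4'-(propan-2-yl)-3',4'-dihydrospiro[bicyclo[3.1.1]heptane-2,2'-chromene]-5',7'(6'H,8'H)-dione (C4' epimer of 10) | CC(C)[C@@H]1C[C@]2(CC[C@@H]3C[C@H]2C3(C)C)OC2=C1C(=O)C(C)(C)C(=O)C2(C)C
F0 | step 3 | none | none
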